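The dihydrofuran ring of the target (O1, C2, C3, C3a, C7a) with its exocyclic diarylmethine Cα is read as the C ring of a flavan-3-ol after a 1,2-shift of the ring oxygen: furan O1/C2/C3/C3a are flavan O1/C3/C4/C4a and Cα is flavan C2. Everything rests on disconnecting the furan O1–C2 bond and the Cα–C8′ bond to the catechin unit. In one operation, ionisation of benzylated (−)-epicatechin 3-triflate contracts the pyran ring and the rearranged benzylic ion is captured by C8 of perbenzylated (+)-catechin, setting furan C2 and Cα. The precursor is the 5,7,3′,4′-tetra-O-benzyl epicatechin triflate, generated in the flask beside excess penta-O-benzylcatechin.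

Key step: step 4

Remark: the configurations were re-derived and need no correction. The target is 2S at the furan carbon, R at Cα and 2R,3S in the flavan unit, which (2R,3R)-epicatechin reaches by inversion at both C3 and C2 (the Cα descriptor stays R only because the CIP ranking changes).
Remark: the catechin 3-hydroxyl is carried as a benzyl ether rather than an ester, so that one hydrogenolysis ends the synthesis. The labile triflate is made and consumed in one flask in the presence of the nucleophile.

Step 1
Reactants: 1 (−)-epicatechin [(2R,3R)-2-(3,4-dihydroxyphenyl)chroman-3,5,7-triol]; 2 benzyl bromide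
Product: 3 5,7,3′,4′-tetra-O-benzyl-(−)-epicatechin [(2R,3R)-5,7-bis(benzyloxy)-2-[3,4-bis(benzyloxy)phenyl]chroman-3-ol]
Conditions: BnBr (4.2 equiv), K2CO3 (4.5 equiv), DMF, −10 °C → rt, Ar
Reagents that add atoms: benzyl bromide (2), BrCc1ccccc1
Why: Williamson ether synthesis in which carbonate ionises only the four phenols, so SN2 benzylation caps them while the secondary 3-OH stays free and C2/C3 are untouched; the weak base, low temperature and exclusion of air are chosen to hold back C-benzylation of the phloroglucinol ring and C2 epimerisation.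

Step 2
Reactants: 4 (+)-catechin [(2R,3S)-2-(3,4-dihydroxyphenyl)chroman-3,5,7-triol]; 2 benzyl bromide
Product: 5 5,7,3′,4′-tetra-O-benzyl-(+)-catechin [(2R,3S)-5,7-bis(benzyloxy)-2-[3,4-bis(benzyloxy)phenyl]chroman-3-ol]
Conditions: BnBr (4.2 equiv), K2CO3 (4.5 equiv), DMF, 0 °C → rt, Ar
Reagents that add atoms: benzyl bromide (2), BrCc1ccccc1
Why: The same phenol-selective Williamson ether synthesis as in step 1, applied to the more robust 2,3-trans flavanol without change at either stereocentre.

Step 3
Reactants: 5 5,7,3′,4′-tetra-O-benzyl-(+)-catechin; 2 benzyl bromide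
Product: 6 3,5,7,3′,4′-penta-O-benzyl-(+)-catechin [(2R,3S)-3,5,7-tris(benzyloxy)-2-[3,4-bis(benzyloxy)phenyl]chroman]
Conditions: NaH (1.3 equiv), BnBr (1.3 equiv), Bu4NI (cat.), THF, 0 °C → rt
Reagents that add atoms: benzyl bromide (2), BrCc1ccccc1
Why: Williamson ether synthesis on the sodium alkoxide of the only remaining hydroxyl; with every phenol already etherified no ring opening to a quinone methide is possible, so the 2R,3S configuration is retained.

Step 4
Reactants: 3 5,7,3′,4′-tetra-O-benzyl-(−)-epicatechin; 6 3,5,7,3′,4′-penta-O-benzyl-(+)-catechin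
Product: 9 nona-O-benzyl ether of the target [(2S)-4,6-bis(benzyloxy)-2,3-dihydrobenzofuran-2-yl-(R)-[3,4-bis(benzyloxy)phenyl]methyl unit on C8 of penta-O-benzyl-(+)-catechin], via epicatechin 3-triflate 7 (not isolated), via oxiranium triflate 8 (not isolated)
Conditions: 6 (3 equiv), 2,6-di-tert-butyl-4-methylpyridine (3 equiv), 4 Å MS, CH2Cl2, −78 °C; Tf2O (1.05 equiv) dropwise; −78 → −30 °C; then aq NaHCO3
Reagents that add atoms: none
Why: Proposed new method: Triflation of the 3-OH gives 7, whose half-chair with the 2-aryl group axial and the triflate equatorial places C2–O1 antiperiplanar to C3–OTf, so the ring oxygen expels triflate from the rear to form the O-aryl oxiranium ion 8; its benzylic C–O bond, weakened by the 4-benzyloxyphenyl group, is then opened at that carbon and anti to oxygen by C8 of 6, and the base removes the arene proton. The closest known reaction type is the ring contraction of 3-hydroxy or 3-sulfonyloxy chromans, tetrahydropyrans and pyranosides through neighbouring ring-oxygen participation with capture by fluoride or solvent, joined here to the Friedel–Crafts alkylation of benzylated flavan-3-ols at C8 by benzylic cations; interception of the rearranged ion by an arene is the untested part. The dihydrofuran ring is closed by attack of O1 on C3, 5-exo-tet with respect to the new five-membered ring (3-exo-tet for the transient oxiranium), and is the ring that remains once C2–O1 has broken. Furan C2 is set by this stereospecific rear-side substitution (3R of 3 becomes 2S) and Cα by anti opening of the bridged ion (inversion at the former C2, the descriptor staying R because the CIP ranking changes), so both derive from the two stereocentres of epicatechin. The step needs oxygen shift to win over hydride shift, elimination and migration of C4a, which the cation-stabilising B ring at the migration origin and a base too hindered for E2 should secure; it needs C8 rather than C6 attack, favoured because C6 of 6 lies between two benzyloxy groups; and it needs cross-coupling rather than self-alkylation, for which 6 is used in threefold excess.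

Step 5
Reactants: 9 nona-O-benzyl ether of the target
Product: 10 target, (2R,3S)-2-(3,4-dihydroxyphenyl)-8-{(R)-(3,4-dihydroxyphenyl)[(2S)-4,6-dihydroxy-2,3-dihydro-1-benzofuran-2-yl]methyl}chroman-3,5,7-triol
Conditions: H2 (1 atm), 20% Pd(OH)2/C, THF/MeOH/H2O, rt; filtration under Ar, lyophilisation
Reagents that add atoms: none
Why: Catalytic hydrogenolysis (O-debenzylation) of eight aryl and one alkyl benzyl ether over palladium hydroxide is the standard unmasking of perbenzylated flavan-3-ol oligomers; the ring C–O bonds of the chroman and dihydrobenzofuran and the diarylmethine C–C bonds should survive at 1 atm and room temperature, and no stereocentre is involved.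

Compound list
1 | (−)-epicatechin, (2R,3R) | O[C@@H]1Cc2c(O)cc(O)cc2O[C@@H]1c1ccc(O)c(O)c1 | starting material
2 | benzyl bromide | BrCc1ccccc1 | starting material
3 | 5,7,3′,4′-tetra-O-benzyl-(−)-epicatechin, (2R,3R) | O[C@@H]1Cc2c(OCc3ccccc3)cc(OCc3ccccc3)cc2O[C@@H]1c1ccc(OCc2ccccc2)c(OCc2ccccc2)c1 | intermediate
4 | (+)-catechin, (2R,3S) | O[C@H]1Cc2c(O)cc(O)cc2O[C@@H]1c1ccc(O)c(O)c1 | starting material
5 | 5,7,3′,4′-tetra-O-benzyl-(+)-catechin, (2R,3S) | O[C@H]1Cc2c(OCc3ccccc3)cc(OCc3ccccc3)cc2O[C@@H]1c1ccc(OCc2ccccc2)c(OCc2ccccc2)c1 | intermediate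
6 | 3,5,7,3′,4′-penta-O-benzyl-(+)-catechin, (2R,3S) | O(Cc3ccccc3)[C@H]1Cc2c(OCc3ccccc3)cc(OCc3ccccc3)cc2O[C@@H]1c1ccc(OCc2ccccc2)c(OCc2ccccc2)c1 | intermediate
7 | 5,7,3′,4′-tetra-O-benzyl-(−)-epicatechin 3-O-triflate, (2R,3R), not isolated | FC(F)(F)S(=O)(=O)O[C@@H]1Cc2c(OCc3ccccc3)cc(OCc3ccccc3)cc2O[C@@H]1c1ccc(OCc2ccccc2)c(OCc2ccccc2)c1 | intermediate
8 | O-aryl oxiranium triflate: O1 bridges the former C2 (R) and C3 (S), aryl and ring CH2 cis on the three-membered ring, not isolated | c1(OCc4ccccc4)cc(OCc4ccccc4)c2c(c1)[O+]3[C@H](c1ccc(OCc4ccccc4)c(OCc4ccccc4)c1)[C@@H]3C2.[O-]S(=O)(=O)C(F)(F)F | intermediate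
9 | nona-O-benzyl ether of the target: (2R,3S)-3,5,7-tris(benzyloxy)-2-[3,4-bis(benzyloxy)phenyl]-8-{(R)-[3,4-bis(benzyloxy)phenyl][(2S)-4,6-bis(benzyloxy)-2,3-dihydro-1-benzofuran-2-yl]methyl}chroman | c1(OCc4ccccc4)cc(OCc4ccccc4)c2c(c1)O[C@H]([C@H](c1ccc(OCc4ccccc4)c(OCc4ccccc4)c1)c1c(OCc4ccccc4)cc(OCc4ccccc4)c3c1O[C@H](c1ccc(OCc4ccccc4)c(OCc4ccccc4)c1)[C@@H](OCc4ccccc4)C3)C2 | intermediate
10 | (2R,3S)-2-(3,4-dihydroxyphenyl)-8-{(R)-(3,4-dihydroxyphenyl)[(2S)-4,6-dihydroxy-2,3-dihydro-1-benzofuran-2-yl]methyl}chroman-3,5,7-triol | Oc1cc(O)c2c(c1)O[C@H]([C@H](c1ccc(O)c(O)c1)c1c(O)cc(O)c3c1O[C@H](c1ccc(O)c(O)c1)[C@@H](O)C3)C2 | target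

Total step count: 5
Longest linear sequence: 4 steps (4 → 5 → 6 → 9 → 10; steps 2, 3, 4, 5)

Steps most likely to fail

1. Step 4 (Proposed new method). The triflate may ionise through the aryl-equatorial conformer and collapse by hydride shift or elimination. The rearranged ion may alkylate the A ring of another electrophile molecule before 6 intercepts it. The bridged ion may relax to a free benzylic cation, so that facial control at Cα is lost, and some attack through C6 of 6 is possible. Fallback with known chemistry, setting out from 3 and returning at 9: the rearrangement and the C–C bond formation are separated. Treatment of 3 with DAST (CH2Cl2, −78 → 0 °C) is the known deoxyfluorinative ring contraction by ring-oxygen participation with fluoride capture. It should give (2S)-4,6-bis(benzyloxy)-2-{(S)-[3,4-bis(benzyloxy)phenyl]fluoromethyl}-2,3-dihydro-1-benzofuran F1, which can be isolated and its configuration checked. F1 is then used in a Friedel–Crafts benzylation of excess 6 under C–F activation (hexafluoroisopropanol/CH2Cl2, 0 °C, or BF3·OEt2, −78 °C), which returns to 9. The furan oxygen can again assist departure of fluoride, so the same anti opening is expected; any Cα epimer would be removed by chromatography at the stage of 9.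

2. Step 5. Removal of nine benzyl groups may stall at partly benzylated material, the benzylic C2–O1 bond of the chroman may be cut on prolonged exposure, and the free polyphenol may oxidise in air during isolation. Fallback, setting out from 9 and returning at 10: non-reductive debenzylation with BCl3 and pentamethylbenzene as benzyl-cation scavenger (CH2Cl2, −78 → −40 °C, MeOH quench, Sephadex LH-20). This Lewis-acid ether cleavage avoids hydrogen and catalyst and leads directly to 10, so no new compound arises (F0).

3. Step 1. C-Benzylation of the phloroglucinol ring and base-induced opening at C2 (epimerisation, oxidation) may erode the supply of 3 from the costlier flavanol. Fallback, setting out from 5 and returning at 3: Dess–Martin oxidation of 5 (CH2Cl2, rt) should give (2R)-5,7-bis(benzyloxy)-2-[3,4-bis(benzyloxy)phenyl]chroman-3-one F2. Reduction with L-Selectride (THF, −78 °C) should deliver hydride to the face opposite the 2-aryl group and give the 2,3-cis alcohol 3. Both operations are known for benzylated catechin and draw on the cheaper (+)-catechin.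

Further compounds
F1 | step 4 | (2S)-4,6-bis(benzyloxy)-2-{(S)-[3,4-bis(benzyloxy)phenyl]fluoromethyl}-2,3-dihydro-1-benzofuran | c1(OCc4ccccc4)cc(OCc4ccccc4)c2c(c1)O[C@H]([C@H](c1ccc(OCc4ccccc4)c(OCc4ccccc4)c1)F)C2
F0 | step 5 | none | none
F2 | step 1 | (2R)-5,7-bis(benzyloxy)-2-[3,4-bis(benzyloxy)phenyl]chroman-3-one | O=C1Cc2c(OCc3ccccc3)cc(OCc3ccccc3)cc2O[C@@H]1c1ccc(OCc2ccccc2)c(OCc2ccccc2)c1
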